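**Retrosynthetic overview**

- The strategy rests on ring B: a 3',5'-dihydroxyphenyl group on C2 whose two C–O bonds sit at the two sterically open meta C–H positions of a plain phenyl ring. Rings A and C and the (2S) centre are those of commercial (S)-pinocembrin.
- C3'–O and C5'–O are traced back to C–B bonds and these to C–H bonds: one iridium-catalysed double C–H borylation of protected 6-geranylpinocembrin, then oxidation.
- The C6–geranyl bond is made by Stille coupling of a 6-iodide with tributyl(geranyl)stannane; the iodide comes from 7-O-MOM-pinocembrin by iodination ortho to the free, chelated 5-OH.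
- No ring is formed in the route; rings A, B and C and the stereocentre are bought.

Key step: step 6

Assumption: commercial (S)-pinocembrin is taken as enantiomerically pure. Because C2 of a flavanone racemises through base-triggered opening of the C2–O1 bond, no flavanone in the route meets a base stronger than a trialkylamine.

**Route**

Step 1
Reactants: 1 (S)-pinocembrin
Product: 2 (2S)-5-hydroxy-7-(methoxymethoxy)-2-phenylchroman-4-one
Conditions: MOMCl (1.2 equiv), i-Pr2NEt (1.5 equiv), CH2Cl2, 0 °C to rt
Reagents that add atoms: chloromethyl methyl ether, COCCl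
Why: Williamson-type O-alkylation in which the free, more acidic 7-OH reacts, while the 5-OH is held in a hydrogen bond to the C4 carbonyl and stays untouched by a near-stoichiometric amount of MOMCl with a hindered amine that is too weak to enolise the ketone.

Step 2
Reactants: 2 (2S)-5-hydroxy-7-(methoxymethoxy)-2-phenylchroman-4-one
Product: 3 (2S)-5-hydroxy-6-iodo-7-(methoxymethoxy)-2-phenylchroman-4-one
Conditions: BnMe3N+ ICl2− (1.05 equiv), CaCO3 (1.5 equiv), CH2Cl2/MeOH (5:2), rt, dark
Reagents that add atoms: benzyltrimethylammonium dichloroiodate, C[N+](C)(C)Cc1ccccc1.Cl[I-]Cl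
Why: Electrophilic aromatic iodination, in which the free chelated 5-OH of a 5-hydroxy-7-alkoxy flavonoid steers iodine to C6 rather than C8, CaCO3 takes up HCl so the MOM ether survives, and one equivalent limits 6,8-diiodination; the position of iodine is to be confirmed by HMBC from the 5-OH proton before going on.

Step 3
Reactants: 3 (2S)-5-hydroxy-6-iodo-7-(methoxymethoxy)-2-phenylchroman-4-one
Product: 4 (2S)-6-iodo-5,7-bis(methoxymethoxy)-2-phenylchroman-4-one
Conditions: MOMCl (4 equiv), i-Pr2NEt (5 equiv), Bu4NI (10 mol%), ClCH2CH2Cl, 50 °C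
Reagents that add atoms: chloromethyl methyl ether, COCCl
Why: O-alkylation of the chelated, iodine-flanked 5-OH is forced by excess MOMCl, MOMI formed in situ (Finkelstein exchange) and mild heat, while the amine base forms no ketone enolate, so the C2–O1 bond is not opened by retro-oxa-Michael (E1cB) elimination and C2 keeps its configuration.

Step 4
Reactants: 5 tributyltin hydride; 6 geranyl bromide
Product: 8 tributyl(geranyl)stannane, via tributylstannyllithium 7 (not isolated)
Conditions: LiN(i-Pr)2 (1.0 equiv), THF, 0 °C; then 6, −78 °C to 0 °C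
Reagents that add atoms: none
Why: The lithium amide deprotonates Bu3SnH to the stannyl anion, which displaces the primary allylic bromide by SN2 at C1 at low temperature and leaves the 2E alkene in place.

Step 5
Reactants: 4 (2S)-6-iodo-5,7-bis(methoxymethoxy)-2-phenylchroman-4-one; 8 tributyl(geranyl)stannane
Product: 9 (2S)-6-geranyl-5,7-bis(methoxymethoxy)-2-phenylchroman-4-one
Conditions: Pd(PPh3)4 (10 mol%), CuI (20 mol%), DMF, 80 °C, degassed
Reagents that add atoms: none
Why: Stille coupling, in which the aryl iodide adds oxidatively to zerovalent palladium, the allyl group is transferred from tin with the help of CuI, and reductive elimination at the less hindered allyl terminus of the favoured syn allyl complex gives the linear 2E geranyl arene; the medium is neutral, so C2 is safe.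

Step 6
Reactants: 9 (2S)-6-geranyl-5,7-bis(methoxymethoxy)-2-phenylchroman-4-one; 10 bis(pinacolato)diboron
Product: 11 (2S)-6-geranyl-5,7-bis(methoxymethoxy)-2-[3,5-bis(4,4,5,5-tetramethyl-1,3,2-dioxaborolan-2-yl)phenyl]chroman-4-one
Conditions: [Ir(OMe)(cod)]2 (3 mol%), 4,4'-di-tert-butyl-2,2'-bipyridine (6 mol%), 10 (2.5 equiv), THF, 65 °C, slow N2 sweep
Reagents that add atoms: none
Why: Iridium-catalysed aromatic C–H borylation: precatalyst, bipyridine and B2pin2 give a trivalent iridium tris(boryl) complex, which cleaves an aryl C–H bond by oxidative addition to a pentavalent iridium hydride and releases Ar–Bpin by reductive elimination, after which B2pin2 restores the tris(boryl) species and HBpin leaves. The closest known reaction type is the sterically governed diborylation of monosubstituted benzenes to 3,5-diborylarenes. No ring is closed and no stereocentre is formed; C2 is not at risk because the medium is neutral and aprotic and no enolate can arise. The selectivity needed is C3'–H and C5'–H over C4'–H, C8–H and the alkenes: C2'–H and C6'–H are blocked by the chromanone on C1', and once one meta carbon bears Bpin the only unhindered C–H left is the other meta one, whereas a first hit at C4' gives a monoboronate with no open C–H, which is the expected by-product and is removed by chromatography. C8–H of ring A is flanked by O1 and the C7 MOM ether, and the two trisubstituted alkenes and all sp3 C–H bonds are poorer substrates for this catalyst than an unhindered aryl C–H; the moderate temperature and the nitrogen sweep that carries off H2 are meant to hold back alkene hydroboration and hydrogenation.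

Step 7
Reactants: 11 (2S)-6-geranyl-5,7-bis(methoxymethoxy)-2-[3,5-bis(4,4,5,5-tetramethyl-1,3,2-dioxaborolan-2-yl)phenyl]chroman-4-one
Product: 12 (2S)-2-(3,5-dihydroxyphenyl)-6-geranyl-5,7-bis(methoxymethoxy)chroman-4-one
Conditions: 30% aq H2O2 (6 equiv), THF/pH 7 phosphate buffer (NaH2PO4/Na2HPO4), 0 °C to rt
Reagents that add atoms: hydrogen peroxide, OO
Why: Oxidation of aryl boronates by hydroperoxide (addition of HOO− to boron, 1,2-shift of the aryl group from B to O, hydrolysis of the borate ester); at pH 7 H2O2 leaves the trisubstituted alkenes and the ketone alone and, unlike alkaline peroxide or perborate, does not expose the fully protected flavanone to base that could open ring C and racemise C2.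

Step 8
Reactants: 12 (2S)-2-(3,5-dihydroxyphenyl)-6-geranyl-5,7-bis(methoxymethoxy)chroman-4-one
Product: 13 schizolaenone C
Conditions: HCl in MeOH (1.25 M), 40 °C, stopped at full conversion
Reagents that add atoms: none
Why: Acid-catalysed acetal methanolysis (transacetalisation to dimethoxymethane) frees first the 5-OH peri to the carbonyl and then the 7-OH; dilute anhydrous HCl protonates the acetal oxygens faster than the trisubstituted alkenes, short exposure limits cyclisation of the geranyl chain onto the flanking phenols, and C2 is stable to acid because ring B has no 4'-OH that could open ring C through a quinone methide.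

**Compound list**

1 | (S)-pinocembrin, (2S)-5,7-dihydroxy-2-phenylchroman-4-one | O=C1C[C@@H](c2ccccc2)Oc2cc(O)cc(O)c21 | starting material
2 | (2S)-5-hydroxy-7-(methoxymethoxy)-2-phenylchroman-4-one | O=C1C[C@@H](c2ccccc2)Oc2cc(OCOC)cc(O)c21 | intermediate
3 | (2S)-5-hydroxy-6-iodo-7-(methoxymethoxy)-2-phenylchroman-4-one | O=C1C[C@@H](c2ccccc2)Oc2cc(OCOC)c(I)c(O)c21 | intermediate
4 | (2S)-6-iodo-5,7-bis(methoxymethoxy)-2-phenylchroman-4-one | O=C1C[C@@H](c2ccccc2)Oc2cc(OCOC)c(I)c(OCOC)c21 | intermediate
5 | tributyltin hydride | CCCC[SnH](CCCC)CCCC | starting material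
6 | geranyl bromide, (2E)-1-bromo-3,7-dimethylocta-2,6-diene | CC(C)=CCC/C(C)=C/CBr | starting material
7 | tributylstannyllithium | [Li][Sn](CCCC)(CCCC)CCCC | intermediate
8 | tributyl(geranyl)stannane, tributyl[(2E)-3,7-dimethylocta-2,6-dien-1-yl]stannane | CC(C)=CCC/C(C)=C/C[Sn](CCCC)(CCCC)CCCC | intermediate
9 | (2S)-6-geranyl-5,7-bis(methoxymethoxy)-2-phenylchroman-4-one (geranyl = (2E)-3,7-dimethylocta-2,6-dien-1-yl) | CC(C)=CCC/C(C)=C/Cc1c(OCOC)cc2c(c1OCOC)C(=O)C[C@@H](c1ccccc1)O2 | intermediate
10 | bis(pinacolato)diboron | CC1(C)OB(OC1(C)C)B1OC(C)(C)C(C)(C)O1 | starting material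
11 | (2S)-6-geranyl-5,7-bis(methoxymethoxy)-2-[3,5-bis(4,4,5,5-tetramethyl-1,3,2-dioxaborolan-2-yl)phenyl]chroman-4-one | CC(C)=CCC/C(C)=C/Cc1c(OCOC)cc2c(c1OCOC)C(=O)C[C@@H](c1cc(B3OC(C)(C)C(C)(C)O3)cc(B3OC(C)(C)C(C)(C)O3)c1)O2 | intermediate
12 | (2S)-2-(3,5-dihydroxyphenyl)-6-geranyl-5,7-bis(methoxymethoxy)chroman-4-one | CC(C)=CCC/C(C)=C/Cc1c(OCOC)cc2c(c1OCOC)C(=O)C[C@@H](c1cc(O)cc(O)c1)O2 | intermediate
13 | schizolaenone C, (2S)-2-(3,5-dihydroxyphenyl)-6-geranyl-5,7-dihydroxychroman-4-one | CC(C)=CCC/C(C)=C/Cc1c(O)cc2c(c1O)C(=O)C[C@@H](c1cc(O)cc(O)c1)O2 | target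

**Totals**

Total step count: 8. Longest linear sequence: 7 steps (steps 1, 2, 3, 5, 6, 7, 8, from 1 to 13); step 4 is a one-step side branch.

**Steps most likely to fail**

1. Step 6. What may go wrong: hydroboration, hydrogenation or isomerisation of the geranyl alkenes by HBpin and H2 on iridium, stalling at the monoboronate stage, or a large share of para borylation that cannot go on to a diboronate. Fallback, setting out from 4 and coming back at 13: the same iridium-catalysed diborylation is run on the iodide 4, which has no alkene and whose C–I bond is tolerated by this catalyst, to give (2S)-6-iodo-5,7-bis(methoxymethoxy)-2-[3,5-bis(pinacolatoboryl)phenyl]chroman-4-one F1. Buffered H2O2 as in step 7 gives (2S)-2-(3,5-dihydroxyphenyl)-6-iodo-5,7-bis(methoxymethoxy)chroman-4-one F2. MOMCl and i-Pr2NEt in CH2Cl2 protect the two unchelated ring B phenols as (2S)-6-iodo-5,7-bis(methoxymethoxy)-2-[3,5-bis(methoxymethoxy)phenyl]chroman-4-one F3. Stille coupling with 8 under the conditions of step 5 gives (2S)-6-geranyl-5,7-bis(methoxymethoxy)-2-[3,5-bis(methoxymethoxy)phenyl]chroman-4-one F4, and methanolic HCl as in step 8 removes all four MOM groups to give 13.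

2. Step 5. What may go wrong: slow oxidative addition at the iodide flanked by two MOM ethers with competing protodeiodination, and allyl transposition or E/Z scrambling at the allylpalladium stage. Fallback, setting out from 4 and coming back at 9: the polarity is reversed. Stannylation of 4 with Me3SnSnMe3 and Pd(PPh3)4 in toluene at 100 °C gives (2S)-5,7-bis(methoxymethoxy)-2-phenyl-6-(trimethylstannyl)chroman-4-one F5. Its Stille coupling with geranyl bromide 6 (Pd2(dba)3, AsPh3, THF, 50 °C) starts from the fast oxidative addition of the allylic bromide, which gives the syn allyl complex directly, and delivers the aryl group to the less hindered terminus to give 9.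

3. Step 3. What may go wrong: incomplete alkylation of the hindered, hydrogen-bonded 5-OH, and, if a stronger base is used to force it, opening of the C2–O1 bond with loss of enantiopurity. Fallback, setting out from 3 and coming back at 13: the 5-OH is acetylated instead (Ac2O, pyridine, cat. 4-dimethylaminopyridine, rt) to (2S)-5-acetoxy-6-iodo-7-(methoxymethoxy)-2-phenylchroman-4-one F6. Stille coupling with 8 as in step 5 gives (2S)-5-acetoxy-6-geranyl-7-(methoxymethoxy)-2-phenylchroman-4-one F7, and diborylation as in step 6 gives (2S)-5-acetoxy-6-geranyl-7-(methoxymethoxy)-2-[3,5-bis(pinacolatoboryl)phenyl]chroman-4-one F8. Methanolic HCl at 40 °C then removes acetate and MOM together, so that no aryl ester meets peroxide, to give (2S)-6-geranyl-5,7-dihydroxy-2-[3,5-bis(pinacolatoboryl)phenyl]chroman-4-one F9, and buffered H2O2 as in step 7 oxidises both boronates to give 13.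

**Further compounds**

F1 | step 6 | (2S)-6-iodo-5,7-bis(methoxymethoxy)-2-[3,5-bis(pinacolatoboryl)phenyl]chroman-4-one | O=C1C[C@@H](c2cc(B3OC(C)(C)C(C)(C)O3)cc(B3OC(C)(C)C(C)(C)O3)c2)Oc2cc(OCOC)c(I)c(OCOC)c21
F2 | step 6 | (2S)-2-(3,5-dihydroxyphenyl)-6-iodo-5,7-bis(methoxymethoxy)chroman-4-one | O=C1C[C@@H](c2cc(O)cc(O)c2)Oc2cc(OCOC)c(I)c(OCOC)c21
F3 | step 6 | (2S)-6-iodo-5,7-bis(methoxymethoxy)-2-[3,5-bis(methoxymethoxy)phenyl]chroman-4-one | O=C1C[C@@H](c2cc(OCOC)cc(OCOC)c2)Oc2cc(OCOC)c(I)c(OCOC)c21
F4 | step 6 | (2S)-6-geranyl-5,7-bis(methoxymethoxy)-2-[3,5-bis(methoxymethoxy)phenyl]chroman-4-one | CC(C)=CCC/C(C)=C/Cc1c(OCOC)cc2c(c1OCOC)C(=O)C[C@@H](c1cc(OCOC)cc(OCOC)c1)O2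
F5 | step 5 | (2S)-5,7-bis(methoxymethoxy)-2-phenyl-6-(trimethylstannyl)chroman-4-one | O=C1C[C@@H](c2ccccc2)Oc2cc(OCOC)c([Sn](C)(C)C)c(OCOC)c21
F6 | step 3 | (2S)-5-acetoxy-6-iodo-7-(methoxymethoxy)-2-phenylchroman-4-one | O=C1C[C@@H](c2ccccc2)Oc2cc(OCOC)c(I)c(OC(C)=O)c21
F7 | step 3 | (2S)-5-acetoxy-6-geranyl-7-(methoxymethoxy)-2-phenylchroman-4-one | CC(C)=CCC/C(C)=C/Cc1c(OCOC)cc2c(c1OC(C)=O)C(=O)C[C@@H](c1ccccc1)O2
F8 | step 3 | (2S)-5-acetoxy-6-geranyl-7-(methoxymethoxy)-2-[3,5-bis(pinacolatoboryl)phenyl]chroman-4-one | CC(C)=CCC/C(C)=C/Cc1c(OCOC)cc2c(c1OC(C)=O)C(=O)C[C@@H](c1cc(B3OC(C)(C)C(C)(C)O3)cc(B3OC(C)(C)C(C)(C)O3)c1)O2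
F9 | step 3 | (2S)-6-geranyl-5,7-dihydroxy-2-[3,5-bis(pinacolatoboryl)phenyl]chroman-4-one | CC(C)=CCC/C(C)=C/Cc1c(O)cc2c(c1O)C(=O)C[C@@H](c1cc(B3OC(C)(C)C(C)(C)O3)cc(B3OC(C)(C)C(C)(C)O3)c1)O2
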